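**Retrosynthetic overview**
- The triene is cut between C8 and C9 (Stille): an (E)-vinylstannane of the complete amido-epoxyquinol core plus the (2E,4E)-5-bromopentadienamide of 2-amino-3-hydroxycyclopentenone (five-membered ring bought as cyclopentane-1,3-dione).
- The oxirane comes from hydroxyl-directed nucleophilic epoxidation of a 4-ethynyl p-quinol, and the quinol from α′,β′-dehydrogenation of a 2-amido-4-alkynylcyclohex-2-enone.
- The cyclohexenone is closed by intramolecular aldol condensation (C2–C3 bond) of an acyclic α-amido keto-aldehyde that already carries the C4 carbinol centre.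
- The keto-aldehyde comes from amide union of (2E,4E,6R)-4,6-dimethyldeca-2,4-dienoic acid (Evans methylation, two Wittig olefinations) with an amino alcohol built from a Sharpless epoxide (Sonogashira, allyl-Grignard opening, epoxidation, ammonolysis).
- Ring order: six-membered carbocycle first (aldol), oxirane second; three branches (acid, core, lower amide) meet in two couplings.

Assumption: the SMILES is taken as drawn, i.e. a (1S,5S,6R) core with the oxirane on the face of the tertiary hydroxyl and a 6R centre in the dienoyl chain; "core numbering" below means C1 ketone, C2 N-bearing carbon, C3 vinyl CH, C4 carbinol carbon, C5/C6 oxirane carbons (C6 next to C1).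

**Upper acid (fragment A)**

Step 1
Reactants: 1 (4R)-4-benzyl-1,3-oxazolidin-2-one; 2 hexanoyl chloride
Product: 3 (4R)-4-benzyl-3-hexanoyl-1,3-oxazolidin-2-one
Conditions: n-BuLi, THF, −78 °C; then 2, −78 → 0 °C
Reagents that add atoms: none
Why: N-acylation of the lithiated oxazolidinone by the acid chloride attaches the Evans auxiliary; no stereocentre is formed.

Step 2
Reactants: 3 (4R)-4-benzyl-3-hexanoyl-1,3-oxazolidin-2-one
Product: 4 (4R)-4-benzyl-3-[(2R)-2-methylhexanoyl]-1,3-oxazolidin-2-one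
Conditions: NaN(SiMe3)2, THF, −78 °C; MeI, −78 → −40 °C
Reagents that add atoms: iodomethane CI
Why: Evans asymmetric alkylation: the chelated Z-sodium enolate is methylated on the face away from the benzyl group, which for the (4R)-auxiliary gives the (2R)-methyl centre (minor diastereomer removed by chromatography).

Step 3
Reactants: 4 (4R)-4-benzyl-3-[(2R)-2-methylhexanoyl]-1,3-oxazolidin-2-one
Product: 5 (2R)-2-methylhexan-1-ol
Conditions: LiBH4, H2O (1.1 equiv), Et2O, 0 °C
Reagents that add atoms: none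
Why: Reductive cleavage of the imide by LiBH4 gives the primary alcohol without touching the α-centre and returns the auxiliary.

Step 4
Reactants: 5 (2R)-2-methylhexan-1-ol
Product: 7 ethyl (2E,4R)-2,4-dimethyloct-2-enoate, via (2R)-2-methylhexanal 6 (not isolated)
Conditions: TEMPO (10 mol %), PhI(OAc)2, CH2Cl2, rt; then Ph3P=C(Me)CO2Et, rt → 40 °C
Reagents that add atoms: ethyl 2-(triphenyl-λ5-phosphanylidene)propanoate CCOC(=O)C(C)=P(c1ccccc1)(c1ccccc1)c1ccccc1
Why: Base-free TEMPO oxidation followed in the same pot by Wittig olefination with the stabilised ylide gives the E-trisubstituted enoate and traps the α-chiral aldehyde before it can epimerise.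

Step 5
Reactants: 7 ethyl (2E,4R)-2,4-dimethyloct-2-enoate
Product: 8 (2E,4R)-2,4-dimethyloct-2-en-1-ol
Conditions: i-Bu2AlH (2.5 equiv), CH2Cl2, −78 °C; Rochelle salt work-up
Reagents that add atoms: none
Why: 1,2-Reduction of the enoate by the aluminium hydride gives the allylic alcohol with the alkene geometry and the allylic centre unchanged.

Step 6
Reactants: 8 (2E,4R)-2,4-dimethyloct-2-en-1-ol
Product: 10 ethyl (2E,4E,6R)-4,6-dimethyldeca-2,4-dienoate, via (2E,4R)-2,4-dimethyloct-2-enal 9 (not isolated)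
Conditions: MnO2 (10 equiv), Ph3P=CHCO2Et, CH2Cl2, rt
Reagents that add atoms: ethyl 2-(triphenyl-λ5-phosphanylidene)acetate CCOC(=O)C=P(c1ccccc1)(c1ccccc1)c1ccccc1
Why: Tandem allylic oxidation–Wittig olefination: the enal is trapped as formed by the stabilised ylide, which gives the new disubstituted alkene E.

Step 7
Reactants: 10 ethyl (2E,4E,6R)-4,6-dimethyldeca-2,4-dienoate
Product: 11 (2E,4E,6R)-4,6-dimethyldeca-2,4-dienoic acid
Conditions: LiOH·H2O, THF/MeOH/H2O, rt; then 1 M HCl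
Reagents that add atoms: lithium hydroxide [Li+].[OH-]
Why: Saponification of the ethyl ester; the remote stereocentre and the diene are not affected.

**Core**

Step 8
Reactants: 12 2-bromoprop-2-en-1-ol; 13 ethynyltri(propan-2-yl)silane
Product: 14 2-methylidene-4-[tri(propan-2-yl)silyl]but-3-yn-1-ol
Conditions: PdCl2(PPh3)2 (2 mol %), CuI (4 mol %), i-Pr2NH, THF, rt
Reagents that add atoms: none
Why: Sonogashira coupling of the vinyl bromide with the terminal alkyne gives the 2-alkynyl allylic alcohol; the free hydroxyl is tolerated.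

Step 9
Reactants: 14 2-methylidene-4-[tri(propan-2-yl)silyl]but-3-yn-1-ol
Product: 15 [(2S)-2-{[tri(propan-2-yl)silyl]ethynyl}oxiran-2-yl]methanol
Conditions: Ti(OiPr)4 (0.2 equiv), L-(+)-diisopropyl tartrate (0.25 equiv), t-BuOOH (2 equiv, decane), 4 Å MS, CH2Cl2, −20 °C
Reagents that add atoms: tert-butyl hydroperoxide CC(C)(C)OO
Why: Sharpless asymmetric epoxidation: the titanium complex of the L-(+)-tartrate delivers oxygen to the face that gives the (S)-2,2-disubstituted oxirane (same sense as (S)-2-methylglycidol), which fixes the future C4.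

Step 10
Reactants: 15 [(2S)-2-{[tri(propan-2-yl)silyl]ethynyl}oxiran-2-yl]methanol
Product: 16 (2S)-2-{[tri(propan-2-yl)silyl]ethynyl}hex-5-ene-1,2-diol
Conditions: CH2=CHCH2MgBr (3 equiv), Et2O/THF, −40 → 0 °C; then H2O
Reagents that add atoms: allylmagnesium bromide C=CC[Mg]Br
Why: SN2 epoxide opening by the Grignard reagent at the unhindered CH2 leaves the C4–O bond intact (configuration retained; Payne equilibration is degenerate here) and the bulky silyl cap blocks SN2′ attack on the alkyne.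

Step 11
Reactants: 16 (2S)-2-{[tri(propan-2-yl)silyl]ethynyl}hex-5-ene-1,2-diol
Product: 17 (2S)-1,2-bis(triethylsilyloxy)-2-{[tri(propan-2-yl)silyl]ethynyl}hex-5-ene
Conditions: Et3SiOTf (2.5 equiv), 2,6-lutidine, CH2Cl2, −78 → 0 °C
Reagents that add atoms: triethylsilyl trifluoromethanesulfonate CC[Si](CC)(CC)OS(=O)(=O)C(F)(F)F
Why: Silylation with the silyl triflate protects both the primary and the hindered tertiary propargylic hydroxyl.

Step 12
Reactants: 17 (2S)-1,2-bis(triethylsilyloxy)-2-{[tri(propan-2-yl)silyl]ethynyl}hex-5-ene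
Product: 18 2-[(3S)-3,4-bis(triethylsilyloxy)-3-{[tri(propan-2-yl)silyl]ethynyl}butyl]oxirane (both oxirane epimers)
Conditions: mCPBA, CH2Cl2, 0 °C → rt
Reagents that add atoms: 3-chloroperoxybenzoic acid OOC(=O)c1cccc(Cl)c1
Why: Prilezhaev epoxidation of the only alkene (the silyl alkyne is inert); the new centre is uncontrolled and is later oxidised to the C1 ketone.

Step 13
Reactants: 18 2-[(3S)-3,4-bis(triethylsilyloxy)-3-{[tri(propan-2-yl)silyl]ethynyl}butyl]oxirane
Product: 19 (5S)-1-amino-5,6-bis(triethylsilyloxy)-5-{[tri(propan-2-yl)silyl]ethynyl}hexan-2-ol (both C2 epimers)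
Conditions: NH3 (saturated in i-PrOH, large excess), 60 °C, sealed tube
Reagents that add atoms: ammonia N
Why: Ammonolysis of the terminal epoxide by SN2 attack at the CH2 gives the 1-amino-2-ol; excess ammonia suppresses double alkylation.

Step 14
Reactants: 19 (5S)-1-amino-5,6-bis(triethylsilyloxy)-5-{[tri(propan-2-yl)silyl]ethynyl}hexan-2-ol; 11 (2E,4E,6R)-4,6-dimethyldeca-2,4-dienoic acid
Product: 20 (2E,4E,6R)-N-[(5S)-2-hydroxy-5,6-bis(triethylsilyloxy)-5-{[tri(propan-2-yl)silyl]ethynyl}hexyl]-4,6-dimethyldeca-2,4-dienamide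
Conditions: EDC·HCl, HOBt, i-Pr2NEt, CH2Cl2, 0 °C → rt
Reagents that add atoms: none
Why: Carbodiimide amide coupling; the primary amine is acylated much faster than the secondary alcohol.

Step 15
Reactants: 20 (2E,4E,6R)-N-[(5S)-2-hydroxy-5,6-bis(triethylsilyloxy)-5-{[tri(propan-2-yl)silyl]ethynyl}hexyl]-4,6-dimethyldeca-2,4-dienamide
Product: 21 (2E,4E,6R)-N-[(5S)-5-formyl-2-oxo-5-(triethylsilyloxy)-7-[tri(propan-2-yl)silyl]hept-6-yn-1-yl]-4,6-dimethyldeca-2,4-dienamide
Conditions: (COCl)2 (6 equiv), DMSO (12 equiv), CH2Cl2, −78 → −30 °C; Et3N, → 0 °C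
Reagents that add atoms: none
Why: Swern oxidation turns the secondary alcohol into the ketone and at the same time converts the primary triethylsilyl ether directly into the aldehyde, while the tertiary silyl ether survives.

Step 16
Reactants: 21 (2E,4E,6R)-N-[(5S)-5-formyl-2-oxo-5-(triethylsilyloxy)-7-[tri(propan-2-yl)silyl]hept-6-yn-1-yl]-4,6-dimethyldeca-2,4-dienamide
Product: 23 (2E,4E,6R)-4,6-dimethyl-N-[(3R)-6-oxo-3-(triethylsilyloxy)-3-{[tri(propan-2-yl)silyl]ethynyl}cyclohex-1-en-1-yl]deca-2,4-dienamide, via aldol adduct 22 (not isolated)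
Conditions: piperidine (0.5 equiv), AcOH (0.5 equiv), 4 Å MS, toluene, 50 °C
Reagents that add atoms: none
Why: Intramolecular aldol condensation (Knoevenagel type): only the acidic N-bearing C2 can reach the non-enolisable aldehyde through a six-membered transition state (C6 would give a four-membered ring), and E1cB dehydration gives the conjugated 2-amido enone with quaternary C4 untouched.

Step 17
Reactants: 23 (2E,4E,6R)-4,6-dimethyl-N-[(3R)-6-oxo-3-(triethylsilyloxy)-3-{[tri(propan-2-yl)silyl]ethynyl}cyclohex-1-en-1-yl]deca-2,4-dienamide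
Product: 25 (2E,4E,6R)-4,6-dimethyl-N-[(3R)-6-oxo-3-(triethylsilyloxy)-3-{[tri(propan-2-yl)silyl]ethynyl}cyclohexa-1,4-dien-1-yl]deca-2,4-dienamide, via silyl dienol ether 24 (not isolated)
Conditions: LiN(SiMe3)2 (2.3 equiv), Me3SiCl (3 equiv), THF, −78 °C; then Pd(OAc)2 (1.1 equiv), MeCN, rt
Reagents that add atoms: none
Why: Saegusa–Ito dehydrogenation: after the amide N–H, the only enolisable position is C6, and divalent palladium oxidises its silyl enol ether to the cross-conjugated dienone (C4 has no hydrogen and cannot be affected).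

Step 18
Reactants: 25 (2E,4E,6R)-4,6-dimethyl-N-[(3R)-6-oxo-3-(triethylsilyloxy)-3-{[tri(propan-2-yl)silyl]ethynyl}cyclohexa-1,4-dien-1-yl]deca-2,4-dienamide
Product: 26 (2E,4E,6R)-N-[(3R)-3-ethynyl-3-hydroxy-6-oxocyclohexa-1,4-dien-1-yl]-4,6-dimethyldeca-2,4-dienamide
Conditions: Bu4NF (2.5 equiv), AcOH (2.5 equiv), THF, 0 °C → rt
Reagents that add atoms: none
Why: Buffered fluoride desilylation removes the tertiary silyl ether and the alkynyl silyl group in one operation, freeing the hydroxyl needed to direct the epoxidation and the terminal alkyne needed for hydrostannation.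

Step 19
Reactants: 26 (2E,4E,6R)-N-[(3R)-3-ethynyl-3-hydroxy-6-oxocyclohexa-1,4-dien-1-yl]-4,6-dimethyldeca-2,4-dienamide
Product: 27 (2E,4E,6R)-N-[(1S,5R,6R)-5-ethynyl-5-hydroxy-2-oxo-7-oxabicyclo[4.1.0]hept-3-en-3-yl]-4,6-dimethyldeca-2,4-dienamide
Conditions: Ph3COOH (2 equiv), NaN(SiMe3)2 (3 equiv), THF, −78 → −20 °C; then AcOH
Reagents that add atoms: triphenylmethyl hydroperoxide OOC(c1ccccc1)(c1ccccc1)c1ccccc1
Why: Hydroxyl-directed Weitz–Scheffer epoxidation: the sodium alkoxide at C4 holds the bulky peroxide anion on its own face, so both oxirane centres form syn to the hydroxyl, and only the unsubstituted C5=C6 enone reacts because the amido-substituted C2=C3 is deactivated.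

**Lower amide (fragment C)**

Step 20
Reactants: 28 pyridinium-1-sulfonate
Product: 29 potassium (1E,3E)-5-oxopenta-1,3-dien-1-olate
Conditions: KOH (aq, excess), −20 → 20 °C
Reagents that add atoms: potassium hydroxide [K+].[OH-]
Why: Hydroxide adds to C2 of the N-sulfonated pyridinium and the ring opens (Zincke-type ring opening) to the all-trans glutaconaldehyde enolate, which crystallises as its potassium salt.

Step 21
Reactants: 29 potassium (1E,3E)-5-oxopenta-1,3-dien-1-olate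
Product: 30 (2E,4E)-5-bromopenta-2,4-dienal
Conditions: Ph3PBr2, CH2Cl2, 0 °C → rt
Reagents that add atoms: bromotriphenylphosphonium bromide Br[P+](c1ccccc1)(c1ccccc1)c1ccccc1.[Br-]
Why: Appel-type bromodeoxygenation of the vinylogous carboxylate: O-phosphonium formation and addition–elimination by bromide give the thermodynamically preferred (E,E)-bromodienal.

Step 22
Reactants: 30 (2E,4E)-5-bromopenta-2,4-dienal
Product: 31 (2E,4E)-5-bromopenta-2,4-dienoic acid
Conditions: NaClO2, NaH2PO4, 2-methylbut-2-ene, t-BuOH/H2O, 0 °C → rt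
Reagents that add atoms: sodium chlorite [Na+].[O-]Cl=O
Why: Pinnick oxidation converts the enal to the acid without touching the bromodiene; the alkene scavenger removes hypochlorite.

Step 23
Reactants: 32 cyclopentane-1,3-dione
Product: 33 3-hydroxy-2-nitrocyclopent-2-en-1-one
Conditions: fuming HNO3, Et2O, 0 °C
Reagents that add atoms: nitric acid O[N+](=O)[O-]
Why: Electrophilic nitration of the enol at C2, the only nucleophilic carbon of the 1,3-dione.

Step 24
Reactants: 33 3-hydroxy-2-nitrocyclopent-2-en-1-one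
Product: 34 2-amino-3-hydroxycyclopent-2-en-1-one hydrochloride
Conditions: H2 (1 atm), Pd/C (10 wt % palladium on carbon), HCl, MeOH, rt
Reagents that add atoms: hydrogen chloride Cl
Why: Catalytic hydrogenation reduces the nitro group to the amine, which is trapped as its hydrochloride so that the aminodione cannot self-condense.

Step 25
Reactants: 31 (2E,4E)-5-bromopenta-2,4-dienoic acid; 34 2-amino-3-hydroxycyclopent-2-en-1-one hydrochloride
Product: 36 (2E,4E)-5-bromo-N-(2-hydroxy-5-oxocyclopent-1-en-1-yl)penta-2,4-dienamide, via acid chloride 35 (not isolated)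
Conditions: (COCl)2, DMF (cat.), CH2Cl2, 0 °C → rt; then 34, Et3N (3 equiv), CH2Cl2, −20 → 0 °C
Reagents that add atoms: none
Why: Amide formation through the acid chloride (Schotten–Baumann-type acylation); any enol ester formed first transfers its acyl group to nitrogen.

**Endgame**

Step 26
Reactants: 27 (2E,4E,6R)-N-[(1S,5R,6R)-5-ethynyl-5-hydroxy-2-oxo-7-oxabicyclo[4.1.0]hept-3-en-3-yl]-4,6-dimethyldeca-2,4-dienamide
Product: 37 (2E,4E,6R)-N-[(1S,5R,6R)-5-hydroxy-2-oxo-5-[(E)-2-(tributylstannyl)ethenyl]-7-oxabicyclo[4.1.0]hept-3-en-3-yl]-4,6-dimethyldeca-2,4-dienamide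
Conditions: Bu3SnH (1.2 equiv, slow addition), PdCl2(PPh3)2 (3 mol %), THF, −20 → 0 °C
Reagents that add atoms: tributylstannane CCCC[SnH](CCCC)CCCC
Why: Palladium-catalysed syn-hydrostannation puts tin on the terminal carbon of the hindered tertiary propargylic alcohol, giving the (E)-vinylstannane; the alkyne reacts faster than the electron-rich amido enone.

Step 27
Reactants: 37 (2E,4E,6R)-N-[(1S,5R,6R)-5-hydroxy-2-oxo-5-[(E)-2-(tributylstannyl)ethenyl]-7-oxabicyclo[4.1.0]hept-3-en-3-yl]-4,6-dimethyldeca-2,4-dienamide; 36 (2E,4E)-5-bromo-N-(2-hydroxy-5-oxocyclopent-1-en-1-yl)penta-2,4-dienamide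
Product: 38 (2E,4E,6R)-N-[(1S,5S,6R)-5-hydroxy-5-[(1E,3E,5E)-7-[(2-hydroxy-5-oxocyclopent-1-en-1-yl)amino]-7-oxohepta-1,3,5-trien-1-yl]-2-oxo-7-oxabicyclo[4.1.0]hept-3-en-3-yl]-4,6-dimethyldeca-2,4-dienamide
Conditions: Pd2(dba)3 (5 mol %), AsPh3 (20 mol %), DMF, rt, dark
Reagents that add atoms: none
Why: Stille cross-coupling on zerovalent palladium joins the vinylstannane and the vinyl bromide with retention of both alkene geometries under neutral conditions that spare the oxirane, enone and free hydroxyls.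

**Compound list**

1 | (4R)-4-benzyl-1,3-oxazolidin-2-one | O=C1N[C@H](Cc2ccccc2)CO1 | starting material
2 | hexanoyl chloride | CCCCCC(Cl)=O | starting material
3 | (4R)-4-benzyl-3-hexanoyl-1,3-oxazolidin-2-one | CCCCCC(=O)N1[C@H](Cc2ccccc2)COC1=O | intermediate
4 | (4R)-4-benzyl-3-[(2R)-2-methylhexanoyl]-1,3-oxazolidin-2-one | CCCC[C@@H](C)C(=O)N1[C@H](Cc2ccccc2)COC1=O | intermediate
5 | (2R)-2-methylhexan-1-ol | CCCC[C@@H](C)CO | intermediate
6 | (2R)-2-methylhexanal | CCCC[C@@H](C)C=O | intermediate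
7 | ethyl (2E,4R)-2,4-dimethyloct-2-enoate | CCCC[C@@H](C)/C=C(C)/C(=O)OCC | intermediate
8 | (2E,4R)-2,4-dimethyloct-2-en-1-ol | CCCC[C@@H](C)/C=C(C)/CO | intermediate
9 | (2E,4R)-2,4-dimethyloct-2-enal | CCCC[C@@H](C)/C=C(C)/C=O | intermediate
10 | ethyl (2E,4E,6R)-4,6-dimethyldeca-2,4-dienoate | CCCC[C@@H](C)/C=C(C)/C=C/C(=O)OCC | intermediate
11 | (2E,4E,6R)-4,6-dimethyldeca-2,4-dienoic acid | CCCC[C@@H](C)/C=C(C)/C=C/C(=O)O | intermediate
12 | 2-bromoprop-2-en-1-ol | OCC(Br)=C | starting material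
13 | ethynyltri(propan-2-yl)silane | C#C[Si](C(C)C)(C(C)C)C(C)C | starting material
14 | 2-methylidene-4-[tri(propan-2-yl)silyl]but-3-yn-1-ol | OCC(=C)C#C[Si](C(C)C)(C(C)C)C(C)C | intermediate
15 | [(2S)-2-{[tri(propan-2-yl)silyl]ethynyl}oxiran-2-yl]methanol | OC[C@@]1(C#C[Si](C(C)C)(C(C)C)C(C)C)CO1 | intermediate
16 | (2S)-2-{[tri(propan-2-yl)silyl]ethynyl}hex-5-ene-1,2-diol | OC[C@@](O)(C#C[Si](C(C)C)(C(C)C)C(C)C)CCC=C | intermediate
17 | (2S)-1,2-bis(triethylsilyloxy)-2-{[tri(propan-2-yl)silyl]ethynyl}hex-5-ene | CC[Si](CC)(CC)OC[C@@](O[Si](CC)(CC)CC)(C#C[Si](C(C)C)(C(C)C)C(C)C)CCC=C | intermediate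
18 | 2-[(3S)-3,4-bis(triethylsilyloxy)-3-{[tri(propan-2-yl)silyl]ethynyl}butyl]oxirane (both oxirane epimers) | CC[Si](CC)(CC)OC[C@@](O[Si](CC)(CC)CC)(C#C[Si](C(C)C)(C(C)C)C(C)C)CCC1CO1 | intermediate
19 | (5S)-1-amino-5,6-bis(triethylsilyloxy)-5-{[tri(propan-2-yl)silyl]ethynyl}hexan-2-ol (both C2 epimers) | CC[Si](CC)(CC)OC[C@@](O[Si](CC)(CC)CC)(C#C[Si](C(C)C)(C(C)C)C(C)C)CCC(O)CN | intermediate
20 | (2E,4E,6R)-N-[(5S)-2-hydroxy-5,6-bis(triethylsilyloxy)-5-{[tri(propan-2-yl)silyl]ethynyl}hexyl]-4,6-dimethyldeca-2,4-dienamide | CC[Si](CC)(CC)OC[C@@](O[Si](CC)(CC)CC)(C#C[Si](C(C)C)(C(C)C)C(C)C)CCC(O)CNC(=O)/C=C/C(C)=C/[C@H](C)CCCC | intermediate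
21 | (2E,4E,6R)-N-[(5S)-5-formyl-2-oxo-5-(triethylsilyloxy)-7-[tri(propan-2-yl)silyl]hept-6-yn-1-yl]-4,6-dimethyldeca-2,4-dienamide | O=C[C@@](O[Si](CC)(CC)CC)(C#C[Si](C(C)C)(C(C)C)C(C)C)CCC(=O)CNC(=O)/C=C/C(C)=C/[C@H](C)CCCC | intermediate
22 | aldol adduct: (2E,4E,6R)-N-[(3S)-2-hydroxy-6-oxo-3-(triethylsilyloxy)-3-{[tri(propan-2-yl)silyl]ethynyl}cyclohexyl]-4,6-dimethyldeca-2,4-dienamide (C1/C2 epimers) | CCCC[C@@H](C)/C=C(C)/C=C/C(=O)NC1C(O)[C@@](O[Si](CC)(CC)CC)(C#C[Si](C(C)C)(C(C)C)C(C)C)CCC1=O | intermediate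
23 | (2E,4E,6R)-4,6-dimethyl-N-[(3R)-6-oxo-3-(triethylsilyloxy)-3-{[tri(propan-2-yl)silyl]ethynyl}cyclohex-1-en-1-yl]deca-2,4-dienamide | CCCC[C@@H](C)/C=C(C)/C=C/C(=O)NC1=C[C@@](O[Si](CC)(CC)CC)(C#C[Si](C(C)C)(C(C)C)C(C)C)CCC1=O | intermediate
24 | silyl dienol ether: (2E,4E,6R)-4,6-dimethyl-N-[(3R)-3-(triethylsilyloxy)-3-{[tri(propan-2-yl)silyl]ethynyl}-6-(trimethylsilyloxy)cyclohexa-1,5-dien-1-yl]deca-2,4-dienamide | CCCC[C@@H](C)/C=C(C)/C=C/C(=O)NC1=C[C@@](O[Si](CC)(CC)CC)(C#C[Si](C(C)C)(C(C)C)C(C)C)CC=C1O[Si](C)(C)C | intermediate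
25 | (2E,4E,6R)-4,6-dimethyl-N-[(3R)-6-oxo-3-(triethylsilyloxy)-3-{[tri(propan-2-yl)silyl]ethynyl}cyclohexa-1,4-dien-1-yl]deca-2,4-dienamide | CCCC[C@@H](C)/C=C(C)/C=C/C(=O)NC1=C[C@@](O[Si](CC)(CC)CC)(C#C[Si](C(C)C)(C(C)C)C(C)C)C=CC1=O | intermediate
26 | (2E,4E,6R)-N-[(3R)-3-ethynyl-3-hydroxy-6-oxocyclohexa-1,4-dien-1-yl]-4,6-dimethyldeca-2,4-dienamide | CCCC[C@@H](C)/C=C(C)/C=C/C(=O)NC1=C[C@@](O)(C#C)C=CC1=O | intermediate
27 | (2E,4E,6R)-N-[(1S,5R,6R)-5-ethynyl-5-hydroxy-2-oxo-7-oxabicyclo[4.1.0]hept-3-en-3-yl]-4,6-dimethyldeca-2,4-dienamide | CCCC[C@@H](C)/C=C(C)/C=C/C(=O)NC1=C[C@@](O)(C#C)[C@@H]2O[C@@H]2C1=O | intermediate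
28 | pyridinium-1-sulfonate | [O-]S(=O)(=O)[n+]1ccccc1 | starting material
29 | potassium (1E,3E)-5-oxopenta-1,3-dien-1-olate | [K+].[O-]/C=C/C=C/C=O | intermediate
30 | (2E,4E)-5-bromopenta-2,4-dienal | Br/C=C/C=C/C=O | intermediate
31 | (2E,4E)-5-bromopenta-2,4-dienoic acid | Br/C=C/C=C/C(=O)O | intermediate
32 | cyclopentane-1,3-dione | O=C1CCC(=O)C1 | starting material
33 | 3-hydroxy-2-nitrocyclopent-2-en-1-one | O=C1CCC(O)=C1[N+](=O)[O-] | intermediate
34 | 2-amino-3-hydroxycyclopent-2-en-1-one hydrochloride | Cl.NC1=C(O)CCC1=O | intermediate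
35 | (2E,4E)-5-bromopenta-2,4-dienoyl chloride | Br/C=C/C=C/C(Cl)=O | intermediate
36 | (2E,4E)-5-bromo-N-(2-hydroxy-5-oxocyclopent-1-en-1-yl)penta-2,4-dienamide | Br/C=C/C=C/C(=O)NC1=C(O)CCC1=O | intermediate
37 | (2E,4E,6R)-N-[(1S,5R,6R)-5-hydroxy-2-oxo-5-[(E)-2-(tributylstannyl)ethenyl]-7-oxabicyclo[4.1.0]hept-3-en-3-yl]-4,6-dimethyldeca-2,4-dienamide | CCCC[C@@H](C)/C=C(C)/C=C/C(=O)NC1=C[C@@](O)(/C=C/[Sn](CCCC)(CCCC)CCCC)[C@@H]2O[C@@H]2C1=O | intermediate
38 | (2E,4E,6R)-N-[(1S,5S,6R)-5-hydroxy-5-[(1E,3E,5E)-7-[(2-hydroxy-5-oxocyclopent-1-en-1-yl)amino]-7-oxohepta-1,3,5-trien-1-yl]-2-oxo-7-oxabicyclo[4.1.0]hept-3-en-3-yl]-4,6-dimethyldeca-2,4-dienamide | CCCC[C@@H](C)/C=C(C)/C=C/C(=O)NC1=C[C@@](O)(/C=C/C=C/C=C/C(=O)NC2=C(O)CCC2=O)[C@@H]2O[C@@H]2C1=O | target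

**Totals**

Total step count: 27.
Longest linear sequence: 15 steps (steps 1–7, 14–19, 26 and 27); the core branch from 12 is 14 steps and the lower amide branch is at most 5.

**Steps most likely to fail, with fallbacks**

Step 16 (aldol condensation of the α-amido ketone). The amido ketone may not enolise cleanly toward C2 in the presence of the hindered aldehyde. The fallback keeps an aldol ring closure but uses a plain methyl ketone and adds nitrogen afterwards. It sets out from 17 and comes back at 23. Wacker oxidation of 17 (PdCl2, CuCl, O2, DMF/H2O) gives (5S)-5,6-bis(triethylsilyloxy)-5-{[tri(propan-2-yl)silyl]ethynyl}hexan-2-one F1. Swern oxidation as in step 15 gives (2S)-5-oxo-2-(triethylsilyloxy)-2-{[tri(propan-2-yl)silyl]ethynyl}hexanal F2. Pyrrolidine/AcOH in toluene closes the ring (only the methyl group can reach the aldehyde) to (4R)-4-(triethylsilyloxy)-4-{[tri(propan-2-yl)silyl]ethynyl}cyclohex-2-en-1-one F3. Iodination with I2/pyridine gives (4R)-2-iodo-4-(triethylsilyloxy)-4-{[tri(propan-2-yl)silyl]ethynyl}cyclohex-2-en-1-one F4. Copper-catalysed amidation of F4 (CuI, N,N′-dimethylethane-1,2-diamine, K2CO3, toluene, 80 °C) with (2E,4E,6R)-4,6-dimethyldeca-2,4-dienamide F5 (from acid 11 with i-BuOCOCl/N-methylmorpholine, then NH3) gives 23.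

Step 19 (hydroxyl-directed epoxidation). The facial ratio may be poor or the dienone may not tolerate the strong base. The fallback builds the oxirane stepwise from an oxygen tethered to the C4 hydroxyl, so the syn relationship is fixed by ring fusion. It sets out from 26 and comes back at 27. PhB(OH)2 with catalytic i-Pr2NH in toluene gives, by boronate-tethered oxa-Michael addition to C5, the cis-fused B-phenyl dioxaborolane of the C4,C5-syn-diol of 2-amido-4-ethynylcyclohex-2-en-1-one F6. Its trimethylsilyl dienol ether (LiN(SiMe3)2, Me3SiCl) is brominated with N-bromosuccinimide at C6 anti to the C5 oxygen to give the trans-6-bromo derivative of that boronate F7; any cis-bromide epimerises through the enol. Transesterification of the boronate with pinacol and K2CO3 in MeOH then closes the oxirane by intramolecular SN2 displacement of bromide by the C5 oxygen, which gives 27.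

Step 26 (hydrostannation). Tin hydride with palladium may reduce the enone or open the oxirane. The fallback avoids tin hydride: the alkyne is coupled first and then reduced trans. It sets out from 27 (with 36) and comes back at 38. Sonogashira coupling of 27 with 36 (Pd(PPh3)4, CuI, i-Pr2NH, THF) gives the 7,8-didehydro analogue of the target (C7≡C8 dienyne) F8. Trans-hydrosilylation with (EtO)3SiH and [Cp*Ru(MeCN)3]PF6 gives the (Z)-vinylsilane carrying Si(OEt)3 on C8 F9. Protodesilylation (Bu4NF, CuI, THF) replaces silicon by hydrogen with retention and gives the (E)-alkene 38.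

**Further compounds**

F1 | step 16 | (5S)-5,6-bis(triethylsilyloxy)-5-{[tri(propan-2-yl)silyl]ethynyl}hexan-2-one | CC[Si](CC)(CC)OC[C@@](O[Si](CC)(CC)CC)(C#C[Si](C(C)C)(C(C)C)C(C)C)CCC(C)=O
F2 | step 16 | (2S)-5-oxo-2-(triethylsilyloxy)-2-{[tri(propan-2-yl)silyl]ethynyl}hexanal | O=C[C@@](O[Si](CC)(CC)CC)(C#C[Si](C(C)C)(C(C)C)C(C)C)CCC(C)=O
F3 | step 16 | (4R)-4-(triethylsilyloxy)-4-{[tri(propan-2-yl)silyl]ethynyl}cyclohex-2-en-1-one | O=C1C=C[C@@](O[Si](CC)(CC)CC)(C#C[Si](C(C)C)(C(C)C)C(C)C)CC1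
F4 | step 16 | (4R)-2-iodo-4-(triethylsilyloxy)-4-{[tri(propan-2-yl)silyl]ethynyl}cyclohex-2-en-1-one | O=C1C(I)=C[C@@](O[Si](CC)(CC)CC)(C#C[Si](C(C)C)(C(C)C)C(C)C)CC1
F5 | step 16 | (2E,4E,6R)-4,6-dimethyldeca-2,4-dienamide | CCCC[C@@H](C)/C=C(C)/C=C/C(N)=O
F6 | step 19 | cis-fused B-phenyl dioxaborolane of the C4,C5-syn-diol of the 2-dienamido-4-ethynylcyclohex-2-en-1-one | CCCC[C@@H](C)/C=C(C)/C=C/C(=O)NC1=C[C@@]2(C#C)[C@@H](CC1=O)OB(c1ccccc1)O2
F7 | step 19 | trans-6-bromo derivative of boronate F6 (bromine anti to the C5 oxygen) | CCCC[C@@H](C)/C=C(C)/C=C/C(=O)NC1=C[C@@]2(C#C)[C@@H]([C@@H](Br)C1=O)OB(c1ccccc1)O2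
F8 | step 26 | 7,8-didehydro analogue of the target (C7≡C8 dienyne) | CCCC[C@@H](C)/C=C(C)/C=C/C(=O)NC1=C[C@@](O)(C#C/C=C/C=C/C(=O)NC2=C(O)CCC2=O)[C@@H]2O[C@@H]2C1=O
F9 | step 26 | (Z)-8-(triethoxysilyl) derivative of the target (silicon cis to C4 across C7=C8) | CCCC[C@@H](C)/C=C(C)/C=C/C(=O)NC1=C[C@@](O)(/C=C(/C=C/C=C/C(=O)NC2=C(O)CCC2=O)[Si](OCC)(OCC)OCC)[C@@H]2O[C@@H]2C1=O
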